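**Retrosynthetic overview**

- The strategy rests on the only stereocentre: the benzylic CH(OH) carbon, bonded to the ipso carbon of the para-phenylene ring B and to the CH2 group on ring C (the 2-aryloxy-3-hydroxyphenyl ring). Cutting the ring B–C(OH) bond opens the 18-membered ring to a chain with an aryl iodide at one end and an arylacetaldehyde at the other.
- Forward, a ligand-controlled nickel/chromium addition of the ring B aryl iodide to the ring C CH2CHO arm forms that bond, the macrocycle and the S centre in one step; buffered fluoride then frees the three phenols.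
- The CH2CHO arm is grown from an aryl nitrile (reduction, methylenation, hydroboration, oxidation) after methyl-to-TBS exchange; the CH2CH2 bridge between rings D and A comes from a Wittig reaction and diimide reduction.
- Ring C–O–ring D is made by SNAr on 2-fluoro-3-methoxybenzonitrile; ring A–O–ring B by Chan–Lam coupling with 4-iodophenylboronic acid.
- Ring order: the four benzene rings are bought; the 18-membered ring is the only ring made (step 12).

Key step: step 12

Remark: the facial preference of the oxazoline–sulfonamide ligand L, N-[2-(4-isopropyl-4,5-dihydro-1,3-oxazol-2-yl)-6-methylphenyl]methanesulfonamide, for an aryl–chromium is assigned by a test reaction; whichever enantiomer gives the S carbinol on the model pair 4-iodoanisole/phenylacetaldehyde is the one to use.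

**Route**

Step 1
Reactants: 1 2-fluoro-3-methoxybenzonitrile; 2 3-hydroxybenzyl alcohol
Product: 3 2-[3-(hydroxymethyl)phenoxy]-3-methoxybenzonitrile
Conditions: K2CO3, DMF, 110 °C
Reagents that add atoms: none
Why: SNAr diaryl ether synthesis, in which K2CO3 deprotonates only the phenol of 2 and its phenoxide displaces the fluoride activated by the ortho nitrile.

Step 2
Reactants: 3 2-[3-(hydroxymethyl)phenoxy]-3-methoxybenzonitrile
Product: 4 [3-(2-cyano-6-methoxyphenoxy)benzyl]triphenylphosphonium bromide
Conditions: PPh3·HBr, MeCN, reflux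
Reagents that add atoms: triphenylphosphine hydrobromide, Br.c1ccc(cc1)P(c1ccccc1)c1ccccc1
Why: One-pot benzylic substitution and phosphonium salt formation, in which HBr converts the benzylic alcohol to the bromide that PPh3 captures, while the nitrile and aryl ethers are inert.

Step 3
Reactants: 5 3-hydroxy-4,5-dimethoxybenzaldehyde; 6 4-iodophenylboronic acid
Product: 7 3-(4-iodophenoxy)-4,5-dimethoxybenzaldehyde
Conditions: Cu(OAc)2 (2 equiv), pyridine, 4 Å molecular sieves, CH2Cl2, air, rt
Reagents that add atoms: none
Why: Chan–Lam O-arylation, in which the boronic acid transmetalates to copper and the aryl group passes to the phenoxide at room temperature, where the C–I bond does not react with copper.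

Step 4
Reactants: 4 [3-(2-cyano-6-methoxyphenoxy)benzyl]triphenylphosphonium bromide; 7 3-(4-iodophenoxy)-4,5-dimethoxybenzaldehyde
Product: 9 2-[3-[2-[3-(4-iodophenoxy)-4,5-dimethoxyphenyl]ethenyl]phenoxy]-3-methoxybenzonitrile (E/Z mixture), via phosphonium ylide 8 (not isolated)
Conditions: KOtBu (1.05 equiv), THF, 0 °C → rt
Reagents that add atoms: none
Why: Wittig olefination of a semi-stabilised benzylic ylide with the aryl aldehyde; the E/Z ratio is immaterial because step 5 removes the double bond, and nitrile, iodide and ethers are spectators.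

Step 5
Reactants: 9 stilbene nitrile (E/Z mixture)
Product: 10 2-[3-[2-[3-(4-iodophenoxy)-4,5-dimethoxyphenyl]ethyl]phenoxy]-3-methoxybenzonitrile
Conditions: TsNHNH2 (excess, in portions), aq. NaOAc, DME, reflux
Reagents that add atoms: none
Why: Diimide reduction, in which HN=NH generated from the sulfonyl hydrazide delivers H2 to the C=C bond in a concerted way and leaves the aryl iodide and nitrile untouched, as hydrogenation over palladium would not.

Step 6
Reactants: 10 bibenzyl nitrile, tris-methyl ether
Product: 12 2-[3-[2-[3,4-dihydroxy-5-(4-iodophenoxy)phenyl]ethyl]phenoxy]-3-hydroxybenzonitrile, via boron aryloxide 11 (not isolated)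
Conditions: BBr3 (7 equiv), CH2Cl2, −78 °C → rt; then ice-water
Reagents that add atoms: none
Why: Lewis-acid ether cleavage (BBr3 demethylation), in which bromide attacks the O-methyl carbon of each boron-activated aryl methyl ether, whereas the diaryl ethers, nitrile and aryl iodide offer no sp3 carbon; the air-sensitive triphenol is silylated at once.

Step 7
Reactants: 12 triphenol nitrile
Product: 13 3-(tert-butyldimethylsilyloxy)-2-[3-[2-[3,4-bis(tert-butyldimethylsilyloxy)-5-(4-iodophenoxy)phenyl]ethyl]phenoxy]benzonitrile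
Conditions: TBSCl (5 equiv), imidazole (10 equiv), DMF, rt → 40 °C
Reagents that add atoms: tert-butyldimethylsilyl chloride, CC(C)(C)[Si](C)(C)Cl
Why: Imidazole-promoted silylation of phenols, run with excess reagent so that the flanked central oxygen of ring A is also capped.

Step 8
Reactants: 13 tris-TBS nitrile
Product: 15 3-(tert-butyldimethylsilyloxy)-2-[3-[2-[3,4-bis(tert-butyldimethylsilyloxy)-5-(4-iodophenoxy)phenyl]ethyl]phenoxy]benzaldehyde, via aluminium aldimine 14 (not isolated)
Conditions: i-Bu2AlH (1.5 equiv), toluene, −78 → −20 °C; then aq. KNaC4H4O6, rt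
Reagents that add atoms: water, O
Why: Partial reduction of an aryl nitrile with i-Bu2AlH, in which one hydride gives the N-aluminio aldimine that is stable in the cold and is hydrolysed to the aldehyde on work-up; aryl silyl ethers and the aryl iodide are inert at this temperature.

Step 9
Reactants: 15 tris-TBS benzaldehyde
Product: 16 the corresponding styrene (CH=CH2 in place of CHO on ring C)
Conditions: Ph3PCH3Br (1.5 equiv), KN(SiMe3)2 (1.4 equiv), THF, 0 °C; then 15, −78 → 0 °C
Reagents that add atoms: methyltriphenylphosphonium bromide, C[P+](c1ccccc1)(c1ccccc1)c1ccccc1.[Br-]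
Why: Wittig methylenation with the non-stabilised ylide, made with a slight deficit of base so that no free amide attacks the aryl silyl ethers.

Step 10
Reactants: 16 tris-TBS styrene
Product: 18 the 2-arylethanol (CH2CH2OH on ring C), via B-alkyl-9-BBN borane 17 (not isolated)
Conditions: 9-BBN (2 equiv), THF, 0 °C → rt; then 3 M aq. NaOAc, 30% H2O2, 0 °C → rt
Reagents that add atoms: hydrogen peroxide, OO
Why: Hydroboration–oxidation, in which 9-BBN places boron on the terminal carbon of the styrene (anti-Markovnikov) and the acetate-buffered peroxide replaces boron by OH without the hydroxide that would strip aryl silyl ethers.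

Step 11
Reactants: 18 tris-TBS 2-arylethanol
Product: 19 seco iodo-aldehyde: 2-[3-(tert-butyldimethylsilyloxy)-2-[3-[2-[3,4-bis(tert-butyldimethylsilyloxy)-5-(4-iodophenoxy)phenyl]ethyl]phenoxy]phenyl]acetaldehyde
Conditions: Dess–Martin periodinane (1.3 equiv), NaHCO3, CH2Cl2, 0 °C → rt; used at once
Reagents that add atoms: none
Why: Dess–Martin oxidation of the primary alcohol stops at the aldehyde under buffered, non-aqueous conditions that neither enolise nor over-oxidise the arylacetaldehyde.

Step 12
Reactants: 19 seco iodo-aldehyde, tris-TBS ether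
Product: 21 (S)-macrocyclic carbinol, tris-TBS ether (18-membered ring: ring A meta –O– ring B para –CH(OH)–CH2– ring C ortho –O– ring D meta –CH2CH2– back to ring A; S at CH(OH)), via chromium alkoxide 20 (not isolated)
Conditions: CrCl2 (4 equiv), ligand L (4.4 equiv), Et3N (4.4 equiv), MeCN, rt; NiCl2(2,9-dimethyl-1,10-phenanthroline) (10 mol%); 19 in THF by syringe pump over 12 h to 2 mM, rt; aq. ethylenediamine work-up
Reagents that add atoms: none
Why: Proposed new method: CrCl2 reduces the nickel dichloride complex to zerovalent nickel, which inserts into the C–I bond of ring B; the aryl group is handed to trivalent chromium carrying the deprotonated ligand L, and this aryl–chromium adds to the CHO carbon of the ring C arm to give alkoxide 20, which work-up hydrolyses (L and Et3N are recovered). The closest known reaction types are the Nozaki–Hiyama–Kishi macrocyclisation of iodo-aldehydes and the ligand-controlled enantioselective nickel/chromium addition of organic halides to aldehydes; their combination for an aryl iodide closing an 18-membered ring is the untested part. The 18-membered ring closes by intramolecular 1,2-addition in an 18-exo-trig mode, the C=O bond staying outside the ring. The carbinol stereocentre is set by the chiral ligand on chromium alone, as the seco chain has no other stereocentre: aryl delivery to the Re face of the aldehyde gives S. The step needs ring closure over oligomerisation, secured by slow addition to about 2 mM and by the two diaryl ether hinges that fold the chain, and carbonyl addition over enolisation, secured by the low basicity of the aryl–chromium, which also leaves the three aryl silyl ethers alone.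

Step 13
Reactants: 21 (S)-macrocyclic carbinol, tris-TBS ether
Product: 22 CNP0356934.1, the (S)-macrocyclic tetraol (two OH on ring A, one on ring C, benzylic OH)
Conditions: Bu4NF (4 equiv), AcOH (4 equiv), degassed THF, 0 °C
Reagents that add atoms: none
Why: Fluoride-mediated desilylation frees the three phenols; the acetic acid buffer keeps the medium from turning basic, so the catechol is not oxidised and the benzylic carbinol, whose configuration is not touched, neither eliminates nor ionises.

**Compound list**

1 | 2-fluoro-3-methoxybenzonitrile | COc1cccc(C#N)c1F | starting material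
2 | 3-hydroxybenzyl alcohol | OCc1cccc(O)c1 | starting material
3 | 2-[3-(hydroxymethyl)phenoxy]-3-methoxybenzonitrile | COc1cccc(C#N)c1Oc1cccc(CO)c1 | intermediate
4 | [3-(2-cyano-6-methoxyphenoxy)benzyl]triphenylphosphonium bromide | COc1cccc(C#N)c1Oc1cccc(C[P+](c2ccccc2)(c2ccccc2)c2ccccc2)c1.[Br-] | intermediate
5 | 3-hydroxy-4,5-dimethoxybenzaldehyde | COc1cc(C=O)cc(O)c1OC | starting material
6 | 4-iodophenylboronic acid | OB(O)c1ccc(I)cc1 | starting material
7 | 3-(4-iodophenoxy)-4,5-dimethoxybenzaldehyde | COc1cc(C=O)cc(Oc2ccc(I)cc2)c1OC | intermediate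
8 | phosphonium ylide from 4 | COc1cccc(C#N)c1Oc1cccc(C=P(c2ccccc2)(c2ccccc2)c2ccccc2)c1 | intermediate
9 | stilbene nitrile, E/Z mixture | COc1cccc(C#N)c1Oc1cccc(C=Cc2cc(OC)c(OC)c(Oc3ccc(I)cc3)c2)c1 | intermediate
10 | bibenzyl nitrile, tris-methyl ether | COc1cccc(C#N)c1Oc1cccc(CCc2cc(OC)c(OC)c(Oc3ccc(I)cc3)c2)c1 | intermediate
11 | boron aryloxide (ring A catechol as cyclic bromoboronate, ring C phenol as dibromoboryl ether) | N#Cc1cccc(OB(Br)Br)c1Oc1cccc(CCc2cc3OB(Br)Oc3c(Oc3ccc(I)cc3)c2)c1 | intermediate
12 | triphenol nitrile | N#Cc1cccc(O)c1Oc1cccc(CCc2cc(O)c(O)c(Oc3ccc(I)cc3)c2)c1 | intermediate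
13 | tris-TBS nitrile | N#Cc1cccc(O[Si](C)(C)C(C)(C)C)c1Oc1cccc(CCc2cc(O[Si](C)(C)C(C)(C)C)c(O[Si](C)(C)C(C)(C)C)c(Oc3ccc(I)cc3)c2)c1 | intermediate
14 | N-(diisobutylaluminio) aldimine | CC(C)C[Al](CC(C)C)N=Cc1cccc(O[Si](C)(C)C(C)(C)C)c1Oc1cccc(CCc2cc(O[Si](C)(C)C(C)(C)C)c(O[Si](C)(C)C(C)(C)C)c(Oc3ccc(I)cc3)c2)c1 | intermediate
15 | tris-TBS benzaldehyde | O=Cc1cccc(O[Si](C)(C)C(C)(C)C)c1Oc1cccc(CCc2cc(O[Si](C)(C)C(C)(C)C)c(O[Si](C)(C)C(C)(C)C)c(Oc3ccc(I)cc3)c2)c1 | intermediate
16 | tris-TBS styrene | C=Cc1cccc(O[Si](C)(C)C(C)(C)C)c1Oc1cccc(CCc2cc(O[Si](C)(C)C(C)(C)C)c(O[Si](C)(C)C(C)(C)C)c(Oc3ccc(I)cc3)c2)c1 | intermediate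
17 | B-(2-arylethyl)-9-borabicyclo[3.3.1]nonane | C1CCC2CCCC1B2CCc1cccc(O[Si](C)(C)C(C)(C)C)c1Oc1cccc(CCc2cc(O[Si](C)(C)C(C)(C)C)c(O[Si](C)(C)C(C)(C)C)c(Oc3ccc(I)cc3)c2)c1 | intermediate
18 | tris-TBS 2-arylethanol | OCCc1cccc(O[Si](C)(C)C(C)(C)C)c1Oc1cccc(CCc2cc(O[Si](C)(C)C(C)(C)C)c(O[Si](C)(C)C(C)(C)C)c(Oc3ccc(I)cc3)c2)c1 | intermediate
19 | seco iodo-aldehyde, tris-TBS ether | O=CCc1cccc(O[Si](C)(C)C(C)(C)C)c1Oc1cccc(CCc2cc(O[Si](C)(C)C(C)(C)C)c(O[Si](C)(C)C(C)(C)C)c(Oc3ccc(I)cc3)c2)c1 | intermediate
20 | chromium alkoxide of the macrocyclic carbinol, bearing Cl and ligand L (ligand stereocentre left unspecified in the SMILES) | CC(C)(C)[Si](C)(C)Oc1cc2cc(c1O[Si](C)(C)C(C)(C)C)Oc1ccc(cc1)[C@@H](O[Cr](Cl)N(c1c(C)cccc1C1=NC(C(C)C)CO1)S(C)(=O)=O)Cc1cccc(O[Si](C)(C)C(C)(C)C)c1Oc1cccc(c1)CC2 | intermediate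
21 | (S)-macrocyclic carbinol, tris-TBS ether | CC(C)(C)[Si](C)(C)Oc1cc2cc(c1O[Si](C)(C)C(C)(C)C)Oc1ccc(cc1)[C@@H](O)Cc1cccc(O[Si](C)(C)C(C)(C)C)c1Oc1cccc(c1)CC2 | intermediate
22 | CNP0356934.1, (S)-macrocyclic tetraol | Oc1cc2cc(c1O)Oc1ccc(cc1)[C@@H](O)Cc1cccc(O)c1Oc1cccc(c1)CC2 | target

**Totals and risks**

Total step count: 13. Longest linear sequence: 12 steps (steps 1, 2, 4 to 13); step 3 is the one-step branch.

Steps most likely to fail:

1. Step 12 (the proposed method). Oligomerisation may outrun ring closure, the aryl–chromium may be protonated before it adds, or the ligand may discriminate the aldehyde faces poorly in the ring-constrained transition state. Fallback, setting out from 19 and coming back at 21: close the ring without any chiral ligand under standard conditions (CrCl2 in excess, catalytic NiCl2, DMF/THF, syringe-pump addition) to give the racemic macrocyclic carbinol F1. Oxidise it with Dess–Martin periodinane to the macrocyclic aryl benzyl ketone F2, then reduce this by asymmetric transfer hydrogenation with RuCl(p-cymene)[(S,S)-TsDPEN] in HCO2H/Et3N. By the acetophenone model this should give the S carbinol 21, so the stereocentre is then set by ketone reduction, not by C–C bond formation.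

2. Step 5. Diimide saturates the E-stilbene slowly and disproportionates, so reduction may stall with alkene left in the product. Fallback, setting out from 4 and 5 and coming back at 10: run the Wittig reaction of 4 with the free phenol aldehyde 5 (KOtBu, 2.2 equiv) to give the stilbene phenol F3. Hydrogenate it over Pd/C (H2, EtOAc), which is safe because no iodide is present yet, to give the bibenzyl phenol F4. Then install the iodoaryl ring by Chan–Lam coupling of F4 with 6 (Cu(OAc)2, pyridine) to reach 10.

3. Step 10. Aryl silyl ethers may be lost during the oxidative work-up, or some boron may add at the benzylic carbon. Fallback, setting out from 15 and coming back at 19: treat 15 with the ylide from Ph3PCH2OMe·Cl and KN(SiMe3)2 to give the methyl enol ether F5 (E/Z), and hydrolyse it under near-neutral conditions (Hg(OAc)2, aqueous THF, 0 °C; then KI) directly to aldehyde 19, bypassing 16 and 18.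

**Further compounds**

F1 | step 12 | racemic macrocyclic carbinol, tris-TBS ether | CC(C)(C)[Si](C)(C)Oc1cc2cc(c1O[Si](C)(C)C(C)(C)C)Oc1ccc(cc1)C(O)Cc1cccc(O[Si](C)(C)C(C)(C)C)c1Oc1cccc(c1)CC2
F2 | step 12 | macrocyclic aryl benzyl ketone, tris-TBS ether | CC(C)(C)[Si](C)(C)Oc1cc2cc(c1O[Si](C)(C)C(C)(C)C)Oc1ccc(cc1)C(=O)Cc1cccc(O[Si](C)(C)C(C)(C)C)c1Oc1cccc(c1)CC2
F3 | step 5 | 2-[3-[2-(3-hydroxy-4,5-dimethoxyphenyl)ethenyl]phenoxy]-3-methoxybenzonitrile (E/Z) | COc1cccc(C#N)c1Oc1cccc(C=Cc2cc(O)c(OC)c(OC)c2)c1
F4 | step 5 | 2-[3-[2-(3-hydroxy-4,5-dimethoxyphenyl)ethyl]phenoxy]-3-methoxybenzonitrile | COc1cccc(C#N)c1Oc1cccc(CCc2cc(O)c(OC)c(OC)c2)c1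
F5 | step 10 | methyl enol ether of the homologated aldehyde (ArCH=CHOMe on ring C, E/Z), tris-TBS ether | COC=Cc1cccc(O[Si](C)(C)C(C)(C)C)c1Oc1cccc(CCc2cc(O[Si](C)(C)C(C)(C)C)c(O[Si](C)(C)C(C)(C)C)c(Oc3ccc(I)cc3)c2)c1
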